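**Assumption:** the SMILES has no stereocentre and no E/Z-stereogenic alkene (the prenyl terminus carries two methyls). The target is therefore achiral and needs no asymmetric step. The one stereocentre made en route (carbinol in 8) is racemic and is erased in Step 6.

## Retrosynthetic overview
1. Target ⇒ its 5-O-methyl, 4'-O-MOM ether. The phenols are released last by MOM methanolysis and then chelation-controlled 5-O-demethylation.
2. That 8-prenylflavone ⇒ an acyclic o-(1,1-dimethylallyloxy)aryl ynone. This is the new step: one isomerisation forms both C8–C1'' and O1–C2. The oxygen carrying the tert-prenyl group becomes O1, so the prenyl can only land on C8.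
3. Ynone ⇒ A-ring aldehyde + B-ring terminal alkyne, joined by acetylide addition and then oxidation (C4–C3 bond).
4. A-ring piece ⇐ 4,6-dimethoxysalicylaldehyde (Cu-propargylation, Lindlar). B-ring piece ⇐ 4-hydroxy-2-methoxybenzaldehyde (MOM, Ohira–Bestmann).
5. Ring order: benzene rings A and B are purchased. Only the pyranone C ring is built, in Step 7.

## Route

**Step 1**
Reactants: 1, 2-hydroxy-4,6-dimethoxybenzaldehyde; 2, 3-chloro-3-methylbut-1-yne
Product: 3, 2,4-dimethoxy-6-[(2-methylbut-3-yn-2-yl)oxy]benzaldehyde
Conditions: 2 (1.5 equiv), DBU (1.6 equiv), CuCl2·2H2O (1 mol %), MeCN, 0 °C → rt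
Reagents that add atoms: compound 2, 3-chloro-3-methylbut-1-yne, C#CC(C)(C)Cl
Why: Cu-catalysed tertiary propargylic etherification via a Cu-allenylidene; DBU breaks the OH···O=C hydrogen bond, and acidic acyl phenoxides are good nucleophiles for this O-alkylation.

**Step 2**
Reactants: 3
Product: 4, 2,4-dimethoxy-6-[(2-methylbut-3-en-2-yl)oxy]benzaldehyde (tert-prenyl ether; keep below 30 °C)
Conditions: H2 (1 atm), Lindlar catalyst, quinoline, EtOAc, rt, stop at 1 equiv H2
Reagents that add atoms: none
Why: Lindlar semihydrogenation; the terminal alkyne is reduced much faster than the resulting alkene or the aryl aldehyde on poisoned Pd.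

**Step 3**
Reactants: 5, 4-hydroxy-2-methoxybenzaldehyde
Product: 6, 2-methoxy-4-(methoxymethoxy)benzaldehyde
Conditions: MOMCl, i-Pr2NEt, CH2Cl2, 0 °C → rt
Reagents that add atoms: chloromethyl methyl ether (MOMCl), COCCl
Why: standard MOM protection of an acidic, non-chelated para-formyl phenol.

**Step 4**
Reactants: 6
Product: 7, 1-ethynyl-2-methoxy-4-(methoxymethoxy)benzene
Conditions: Bestmann–Ohira reagent, K2CO3, MeOH, rt
Reagents that add atoms: dimethyl (1-diazo-2-oxopropyl)phosphonate, CC(=O)C(=[N+]=[N-])P(=O)(OC)OC (delivers one carbon)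
Why: Seyferth–Gilbert homologation (Ohira–Bestmann variant) of a non-enolisable aryl aldehyde; MOM and OMe are inert to K2CO3/MeOH.

**Step 5**
Reactants: 7; 4
Product: 8, (±)-1-{2,4-dimethoxy-6-[(2-methylbut-3-en-2-yl)oxy]phenyl}-3-[2-methoxy-4-(methoxymethoxy)phenyl]prop-2-yn-1-ol
Conditions: 7, n-BuLi, THF, −78 °C; then 4, −78 → 0 °C; NH4Cl quench; use crude
Reagents that add atoms: none
Why: 1,2-addition of a lithium acetylide to an aldehyde; the low temperature preserves the tert-prenyl ether, and the racemic carbinol centre is removed in Step 6.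

**Step 6**
Reactants: 8
Product: 9, 1-{2,4-dimethoxy-6-[(2-methylbut-3-en-2-yl)oxy]phenyl}-3-[2-methoxy-4-(methoxymethoxy)phenyl]prop-2-yn-1-one
Conditions: activated MnO2 (15 equiv), CH2Cl2, rt
Reagents that add atoms: none
Why: MnO2 oxidation of a doubly activated (benzylic and propargylic) alcohol under neutral conditions at rt, so the acid- and heat-labile tert-prenyl ether and the MOM group survive.

**Step 7 (key new step)**
Reactants: 9
Product: 10, 5,7-dimethoxy-2-[2-methoxy-4-(methoxymethoxy)phenyl]-8-(3-methylbut-2-en-1-yl)-4H-chromen-4-one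
Conditions: Eu(fod)3 (10 mol %), PhCl (0.05 M), 4 Å MS, 70 °C, Ar
Reagents that add atoms: none (isomerisation, C25H28O7 → C25H28O7)
Why: Proposed new method: Lewis-acid-catalysed "Claisen-triggered cycloisomerisation" of an o-(tert-prenyloxy)aryl ynone — Eu(III) chelates the ynone C=O and the neighbouring aryl-ether O, charge-accelerating the aromatic [3,3] shift; the only free ortho carbon (future C8) bonds to the CH2 terminus, so allyl inversion converts the 1,1-dimethylallyl ether into a linear C-prenyl group; tautomerisation unmasks the phenol exactly where O1 is needed, and this Eu-bound phenol adds 6-endo-dig to the carbonyl-activated alkyne, whose β-carbon is made the electrophilic site by the donor 2,4-dioxygenated aryl group (disfavouring 5-exo aurone formation); C3 protonation then releases the catalyst, so C8–C1'' and O1–C2 form in one atom-economical step with no C6/C8 ambiguity and no stereocentre; the closest known reaction types are the thermal tandem aromatic Claisen/6-endo cyclisation of o-allyloxyaryl enaminones to 8-allylchromones, Eu(fod)3-catalysed Claisen(–Cope) shifts of flavonoid prenyl ethers, and acid- or amine-promoted 6-endo cyclisation of o-hydroxyaryl ynones, and to my knowledge these have not been merged on a tert-prenyl ether/ynone to build a flavone.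

**Step 8**
Reactants: 10
Product: 11, 2-(4-hydroxy-2-methoxyphenyl)-5,7-dimethoxy-8-(3-methylbut-2-en-1-yl)-4H-chromen-4-one
Conditions: 3 M aq HCl/MeOH (1:5), 45 °C
Reagents that add atoms: none
Why: acid-catalysed MOM acetal methanolysis; aryl methyl ethers are inert, and the C8 prenyl has no free ortho OH (it is flanked by 7-OMe and O1), so chroman formation is impossible.

**Step 9**
Reactants: 11
Product: 12, 5-hydroxy-2-(4-hydroxy-2-methoxyphenyl)-7-methoxy-8-(3-methylbut-2-en-1-yl)-4H-chromen-4-one
Conditions: MgI2·OEt2 (4 equiv), THF, reflux; aq Na2S2O3/1 M HCl work-up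
Reagents that add atoms: none
Why: chelation-controlled demethylation; Mg(II) binds C4=O and 5-OMe in a six-membered chelate and iodide removes that methyl by SN2, while the non-chelating 7- and 2'-OMe groups, the free 4'-OH and the prenyl alkene are untouched, as in the same 5-O-demethylation of 8-prenyl-5-methoxyflavanones.

## Compound list
| No. | Name | SMILES | Role |
|---|---|---|---|
| 1 | 2-hydroxy-4,6-dimethoxybenzaldehyde | COc1cc(O)c(C=O)c(OC)c1 | starting material |
| 2 | 3-chloro-3-methylbut-1-yne | C#CC(C)(C)Cl | starting material |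
| 3 | 2,4-dimethoxy-6-[(2-methylbut-3-yn-2-yl)oxy]benzaldehyde | COc1cc(OC(C)(C)C#C)c(C=O)c(OC)c1 | intermediate |
| 4 | 2,4-dimethoxy-6-[(2-methylbut-3-en-2-yl)oxy]benzaldehyde | COc1cc(OC(C)(C)C=C)c(C=O)c(OC)c1 | intermediate |
| 5 | 4-hydroxy-2-methoxybenzaldehyde | COc1cc(O)ccc1C=O | starting material |
| 6 | 2-methoxy-4-(methoxymethoxy)benzaldehyde | COCOc1ccc(C=O)c(OC)c1 | intermediate |
| 7 | 1-ethynyl-2-methoxy-4-(methoxymethoxy)benzene | COCOc1ccc(C#C)c(OC)c1 | intermediate |
| 8 | (±)-propargylic alcohol (racemic, centre erased in Step 6) | COCOc1ccc(C#CC(O)c2c(OC)cc(OC)cc2OC(C)(C)C=C)c(OC)c1 | intermediate |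
| 9 | o-(tert-prenyloxy)aryl ynone | COCOc1ccc(C#CC(=O)c2c(OC)cc(OC)cc2OC(C)(C)C=C)c(OC)c1 | intermediate |
| 10 | 5,7,2'-trimethoxy-4'-(methoxymethoxy)-8-prenylflavone | COCOc1ccc(-c2cc(=O)c3c(OC)cc(OC)c(CC=C(C)C)c3o2)c(OC)c1 | intermediate |
| 11 | 4'-hydroxy-5,7,2'-trimethoxy-8-prenylflavone | COc1cc(O)ccc1-c1cc(=O)c2c(OC)cc(OC)c(CC=C(C)C)c2o1 | intermediate |
| 12 | 5-hydroxy-2-(4-hydroxy-2-methoxyphenyl)-7-methoxy-8-(3-methylbut-2-en-1-yl)-4H-chromen-4-one (achiral) | COc1cc(O)ccc1-c1cc(=O)c2c(O)cc(OC)c(CC=C(C)C)c2o1 | target |

## Summary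
Total steps: 9. Longest linear sequence: 7 (Steps 1, 2, 5, 6, 7, 8, 9; the B-ring branch 3, 4, 5–9 is also 7).

**Three steps most likely to fail**

1. **Step 7 (proposed new cascade).**
   - Risks: ionisation of the tertiary ether with loss of isoprene, giving the 8-H flavone; O→C3 prenyl transfer, giving the 3-prenylflavone; 5-exo closure, giving the aurone; product inhibition of Eu.
   - Fallback (known chemistry, different ring construction): apply Steps 1–2 to commercial 2-hydroxy-4,6-dimethoxyacetophenone. Carry out the ordinary thermal aromatic Claisen (PhNEt2, about 125 °C) to 2-hydroxy-4,6-dimethoxy-3-prenylacetophenone. Esterify (EDC/DMAP) with 2-methoxy-4-(methoxymethoxy)benzoic acid, made by Pinnick oxidation of 6. A Baker–Venkataraman rearrangement (KOH/pyridine) followed by acid cyclodehydration then gives 11, which rejoins the route at Step 9.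

2. **Step 1 (tertiary O-propargylation of a chelated phenol).**
   - Risks: low conversion, or elimination of 2 to the enyne.
   - Fallback: replace the alkyne route with Pd(0) π-allyl etherification. Use Pd(PPh3)4 and tert-butyl (2-methylbut-3-en-2-yl) carbonate in THF at 0 °C, on the pre-formed Cs phenoxide. Kinetic attack at the substituted terminus gives 4 directly and removes Step 2.

3. **Step 9 (selective 5-O-demethylation next to a prenyl group).**
   - Risks: a sluggish reaction, HI addition to the alkene, or loss of a second methyl.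
   - Fallback: change the protecting-group plan. Start from 2,6-dihydroxy-4-methoxybenzaldehyde as its mono-MOM ether, so the future 5-O is MOM. The acid treatment of Step 8 then frees both phenols and Step 9 is not needed.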